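**Plan**
1. The target is read as N-[(2S)-13-(3,4-dimethyl-5-propylfuran-2-yl)-1-hydroxy-3-oxotridecan-2-yl]acetamide. Retrosynthetic cuts, in order: C8–C9 at the centre of the (CH2)10 tether; C3–C4 (ketone from a serine Weinreb amide); C13–furan C2' (furyllithium alkylation); the furan ring itself (2,3-dimethylmaleic anhydride plus a propyl Grignard reagent).
2. Enabling feature: C8 and C9 are unbranched methylenes, C8 four CH2 groups from the C3 ketone and C9 four CH2 groups from furan C2'. A terminal C7=C8 alkene and a primary C9–I are therefore insulated from both sensitive ends, and a nickel-hydride reductive hydroalkylation can join the halves in their final, unprotected form.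
3. The union is therefore the last step. The acid- and oxidant-labile tetraalkylfuran never meets the acid used for N-deprotection, the base-labile α-acetamido-β-hydroxy ketone never meets an organometallic reagent, and nothing has to be removed after the coupling.
4. Forward order: furan ring first (anhydride → hydroxybutenolide → butenolide → trialkylfuran), then the C9–C13 arm by α-lithiation/alkylation and Cl→I exchange. Separately, Boc-L-serine → Weinreb amide → pent-4-enyl ketone → Boc/Ac exchange. Then the C8–C9 coupling.
5. Stereochemistry: the only stereocentre, C2 (S), comes from L-serine and is carried through without enolisation (N-metalated carbamate in the Grignard step, ammonium salt in the deprotection, mild heterogeneous carbonate in the coupling).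

Key step: step 9

Remark: chain atoms are numbered C1 (CH2OH) to C13 (attached to furan C2'); compounds 3–6 are racemic at the carbon that becomes an sp2 furan carbon, so no control is needed there.

**Step 1**
Reactants: 1 2,3-dimethylmaleic anhydride; 2 n-propylmagnesium chloride
Product: 3 5-hydroxy-3,4-dimethyl-5-propylfuran-2(5H)-one (racemic)
Conditions: 2 (1.05 equiv, Et2O solution) added to 1, THF, −78 → −20 °C; then 1 M HCl, 0 °C
Reagents that add atoms: none
Why: Mono-addition of a Grignard reagent to a symmetrical cyclic anhydride opens the ring to a magnesium keto-carboxylate whose hindered, deactivated ketone resists a second addition at low temperature; acidification closes it to the cyclic hemiketal, and the symmetry of 1 removes any regiochemical question.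

**Step 2**
Reactants: 3 5-hydroxy-3,4-dimethyl-5-propylfuran-2(5H)-one
Product: 5 3,4-dimethyl-5-propylfuran-2(5H)-one (racemic), via ring-opened hydroxy acid 4 (not isolated)
Conditions: NaBH4, 1 M aq. NaOH/THF, 0 °C → rt; then 3 M HCl to pH 1, rt
Reagents that add atoms: none
Why: In base 3 exists as the (Z)-keto carboxylate, whose ketone is reduced chemoselectively by borohydride; the cis geometry fixed by the tetrasubstituted C=C forces lactonisation on acidification, and the new carbinol centre is erased on aromatisation in step 3.

**Step 3**
Reactants: 5 3,4-dimethyl-5-propylfuran-2(5H)-one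
Product: 7 3,4-dimethyl-2-propylfuran, via lactol 6 (not isolated)
Conditions: DIBAL-H (1.1 equiv), Et2O, −78 °C; MeOH quench, then 1 M HCl, 0 °C; pentane extraction, careful concentration
Reagents that add atoms: none
Why: DIBAL-H half-reduction of the lactone gives the lactol, and acid-promoted loss of water from the 2-hydroxy-2,5-dihydrofuran is driven by aromatisation (butenolide-to-furan reduction).

**Step 4**
Reactants: 7 3,4-dimethyl-2-propylfuran; 8 1-bromo-5-chloropentane
Product: 10 2-(5-chloropentyl)-3,4-dimethyl-5-propylfuran, via furyllithium 9 (not isolated)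
Conditions: n-BuLi (1.1 equiv), TMEDA, THF, 0 °C → rt; then 8 (1.3 equiv), DMPU, −78 °C → rt
Reagents that add atoms: none
Why: The only ring C–H of 7 is the α-position, which n-BuLi metalates (furan α-lithiation); the furyllithium then displaces bromide in preference to chloride in an SN2 alkylation.

**Step 5**
Reactants: 10 2-(5-chloropentyl)-3,4-dimethyl-5-propylfuran
Product: 11 2-(5-iodopentyl)-3,4-dimethyl-5-propylfuran
Conditions: NaI (5 equiv), acetone, reflux, dark, Ar
Reagents that add atoms: sodium iodide [Na+].[I-]
Why: Finkelstein halide exchange, driven by precipitation of NaCl, gives the primary iodide needed as radical precursor in step 9.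

**Step 6**
Reactants: 12 N-Boc-L-serine
Product: 13 tert-butyl N-[(2S)-3-hydroxy-1-[methoxy(methyl)amino]-1-oxopropan-2-yl]carbamate
Conditions: MeNHOMe·HCl, EDC·HCl, N-methylmorpholine, CH2Cl2, −15 °C → rt
Reagents that add atoms: N,O-dimethylhydroxylamine hydrochloride CNOC.Cl
Why: Carbodiimide-mediated Weinreb amide formation; the urethane N-protection prevents azlactone formation so the (S)-centre of L-serine is retained, and the amine outcompetes the free primary hydroxyl.

**Step 7**
Reactants: 13 tert-butyl N-[(2S)-3-hydroxy-1-[methoxy(methyl)amino]-1-oxopropan-2-yl]carbamate; 14 5-bromopent-1-ene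
Product: 16 tert-butyl N-[(2S)-1-hydroxy-3-oxooct-7-en-2-yl]carbamate, via pent-4-enylmagnesium bromide 15 (not isolated)
Conditions: 14, Mg, THF, rt; resulting 15 (3.5 equiv) added to 13, THF, −15 °C → rt; cold 1 M HCl quench
Reagents that add atoms: none
Why: Weinreb ketone synthesis in which two equivalents of the Grignard reagent deprotonate O–H and N–H and a third adds to give the stable N-methoxy chelate that releases the ketone only on quench; the N-magnesiated carbamate next to C2 suppresses enolisation, so the (S)-configuration should be kept.

**Step 8**
Reactants: 16 tert-butyl N-[(2S)-1-hydroxy-3-oxooct-7-en-2-yl]carbamate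
Product: 18 N-[(2S)-1-hydroxy-3-oxooct-7-en-2-yl]acetamide, via aminoketone hydrochloride 17 (not isolated)
Conditions: 4 M HCl in dioxane, 0 °C → rt; evaporate; then Ac2O (1.1 equiv), NaHCO3, EtOAc/H2O, 0 °C
Reagents that add atoms: acetic anhydride CC(=O)OC(C)=O
Why: Acidolysis of the Boc group leaves the amino ketone as its non-enolising, non-dimerising ammonium salt; Schotten–Baumann acylation in the bicarbonate-buffered two-phase system then acetylates nitrogen selectively over the primary hydroxyl, faster than the free amine can self-condense, and the terminal alkene is inert to both operations.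

**Step 9**
Reactants: 11 2-(5-iodopentyl)-3,4-dimethyl-5-propylfuran; 18 N-[(2S)-1-hydroxy-3-oxooct-7-en-2-yl]acetamide
Product: 19 N-[(2S)-13-(3,4-dimethyl-5-propylfuran-2-yl)-1-hydroxy-3-oxotridecan-2-yl]acetamide (target)
Conditions: NiBr2·diglyme (10 mol %), 4,4'-di-tert-butyl-2,2'-bipyridine (12 mol %), (EtO)2MeSiH (2.5 equiv), Na2CO3 (2 equiv), 11 (1.5 equiv), degassed DMA, rt, Ar, dark; aq. NH4Cl work-up
Reagents that add atoms: none
Why: A bipyridine-ligated nickel hydride, formed from the nickel halide, the silane and carbonate, inserts the terminal C7=C8 alkene of 18 in the anti-Markovnikov sense to give a primary alkylnickel at C8, while low-valent nickel abstracts iodine from 11 to give the primary C9 radical, which is captured at nickel; reductive elimination from the dialkylnickel(III) forms the C8–C9 bond. The closest known reaction type is the nickel-hydride-catalysed reductive anti-Markovnikov hydroalkylation of unactivated terminal alkenes with primary alkyl iodides. No ring is closed and no stereocentre is created; the existing C2 centre only has to survive, which is the reason for an insoluble carbonate at room temperature and the absence of any organometallic reagent. Cross-selectivity is inherent, because the alkene can enter the cycle only by Ni–H insertion and the iodide only by halogen abstraction; linear regioselectivity is secured by the monosubstituted, unbranched alkene, and chain walking towards the ketone is disfavoured by the unhindered bipyridine ligand and the three methylenes between C7 and C3. Alkene insertion is expected to be preferred over hydrosilylation of the C3 ketone, the furan is inert under these reductive, non-acidic conditions, and any O-silylation of the primary alcohol by the silane is reversed on aqueous work-up; using 11 in excess confines homocoupling and reduction by-products to non-polar material that is easily separated from polar 19.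

**Compound list**
1 | 2,3-dimethylmaleic anhydride | CC1=C(C)C(=O)OC1=O | starting material
2 | n-propylmagnesium chloride | CCC[Mg]Cl | starting material
3 | 5-hydroxy-3,4-dimethyl-5-propylfuran-2(5H)-one (racemic) | CCCC1(O)OC(=O)C(C)=C1C | intermediate
4 | (Z)-4-hydroxy-2,3-dimethylhept-2-enoic acid (racemic; sodium salt in the flask) | CCCC(O)/C(C)=C(/C)C(=O)O | intermediate
5 | 3,4-dimethyl-5-propylfuran-2(5H)-one (racemic) | CCCC1OC(=O)C(C)=C1C | intermediate
6 | 3,4-dimethyl-5-propyl-2,5-dihydrofuran-2-ol (stereoisomer mixture) | CCCC1OC(O)C(C)=C1C | intermediate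
7 | 3,4-dimethyl-2-propylfuran | CCCc1occ(C)c1C | intermediate
8 | 1-bromo-5-chloropentane | ClCCCCCBr | starting material
9 | (3,4-dimethyl-5-propylfuran-2-yl)lithium | CCCc1oc([Li])c(C)c1C | intermediate
10 | 2-(5-chloropentyl)-3,4-dimethyl-5-propylfuran | CCCc1oc(CCCCCCl)c(C)c1C | intermediate
11 | 2-(5-iodopentyl)-3,4-dimethyl-5-propylfuran | CCCc1oc(CCCCCI)c(C)c1C | intermediate
12 | N-Boc-L-serine | CC(C)(C)OC(=O)N[C@@H](CO)C(=O)O | starting material
13 | tert-butyl N-[(2S)-3-hydroxy-1-[methoxy(methyl)amino]-1-oxopropan-2-yl]carbamate | CON(C)C(=O)[C@H](CO)NC(=O)OC(C)(C)C | intermediate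
14 | 5-bromopent-1-ene | C=CCCCBr | starting material
15 | pent-4-en-1-ylmagnesium bromide | C=CCCC[Mg]Br | intermediate
16 | tert-butyl N-[(2S)-1-hydroxy-3-oxooct-7-en-2-yl]carbamate | C=CCCCC(=O)[C@H](CO)NC(=O)OC(C)(C)C | intermediate
17 | (2S)-2-amino-1-hydroxyoct-7-en-3-one hydrochloride | C=CCCCC(=O)[C@H](CO)N.Cl | intermediate
18 | N-[(2S)-1-hydroxy-3-oxooct-7-en-2-yl]acetamide | C=CCCCC(=O)[C@H](CO)NC(C)=O | intermediate
19 | N-[(2S)-13-(3,4-dimethyl-5-propylfuran-2-yl)-1-hydroxy-3-oxotridecan-2-yl]acetamide | CCCc1oc(CCCCCCCCCCC(=O)[C@H](CO)NC(C)=O)c(C)c1C | target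

**Count**
Total steps: 9. Longest linear sequence: 6 steps (steps 1–5, then step 9).

**Steps most likely to fail**

Step 9. The carbonate base may enolise C2 of the unprotected α-acetamido-β-hydroxy ketone, leading to epimerisation or retro-aldol loss of the hydroxymethyl group, and the nickel hydride may hydrosilylate the C3 ketone in competition with alkene insertion. The fallback forms the same C8–C9 bond as an alkene without base or hydride and then saturates it; it sets out from 7 and 13 and returns at 19. Furyllithium 9, made from 7 as in step 4, would be alkylated with 6-bromohex-1-ene to give 2-(hex-5-en-1-yl)-3,4-dimethyl-5-propylfuran F1. Weinreb amide 13 would be treated as in step 7 with hex-5-en-1-ylmagnesium bromide F2 (from 6-bromohex-1-ene and Mg) to give tert-butyl N-[(2S)-1-hydroxy-3-oxonon-8-en-2-yl]carbamate F3. As in step 8, this would pass through (2S)-2-amino-1-hydroxynon-8-en-3-one hydrochloride F4 to N-[(2S)-1-hydroxy-3-oxonon-8-en-2-yl]acetamide F5. Olefin cross-metathesis of F5 with an excess of lipophilic F1 (second-generation Ru–NHC benzylidene catalyst, CH2Cl2, 40 °C) should give N-[(2S)-13-(3,4-dimethyl-5-propylfuran-2-yl)-1-hydroxy-3-oxotridec-8-en-2-yl]acetamide F6 as an E/Z mixture. Both isomers converge on 19 on hydrogenation with RhCl(PPh3)3/H2 (benzene–EtOH, rt), which should leave the tetrasubstituted furan and the ketone untouched.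

Step 7. The magnesium alkoxide–carbamate dianion of the unprotected amide may aggregate or precipitate so that addition stalls, and prolonged exposure to excess Grignard reagent may enolise C2. The fallback uses an aprotic, conformationally locked amide; it sets out from 13 and returns at 17. Treating 13 with 2,2-dimethoxypropane and catalytic BF3·OEt2 in acetone should give tert-butyl (4S)-4-[methoxy(methyl)carbamoyl]-2,2-dimethyl-1,3-oxazolidine-3-carboxylate F7. Addition of 15 (1.3 equiv, THF, 0 °C) should then give tert-butyl (4S)-4-(hex-5-enoyl)-2,2-dimethyl-1,3-oxazolidine-3-carboxylate F8. HCl in aqueous dioxane removes the acetonide and the Boc group together to give 17, which is acetylated as in step 8.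

Step 4. Ring metalation may be incomplete, E2 elimination of the bromide may compete with SN2 alkylation, and the volatile trialkylfuran may be lost on handling. The fallback attaches the arm before the furan exists, by carbonyl addition instead of metalation/alkylation; it sets out from 5 (bypassing step 3 as well) and returns at 10. Magnesium insertion into the C–Br bond of 8 (THF) should give 5-chloropentylmagnesium bromide F9. Transmetalation with anhydrous CeCl3 at −78 °C gives (5-chloropentyl)cerium dichloride F10, a weakly basic nucleophile expected to add 1,2 to butenolide 5 instead of deprotonating its γ-position. The resulting 2-(5-chloropentyl)-3,4-dimethyl-5-propyl-2,5-dihydrofuran-2-ol F11 should lose water on dilute acid work-up and aromatise to 10.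

**Further compounds**
F1 | step 9 | 2-(hex-5-en-1-yl)-3,4-dimethyl-5-propylfuran | CCCc1oc(CCCCC=C)c(C)c1C
F2 | step 9 | hex-5-en-1-ylmagnesium bromide | C=CCCCC[Mg]Br
F3 | step 9 | tert-butyl N-[(2S)-1-hydroxy-3-oxonon-8-en-2-yl]carbamate | C=CCCCCC(=O)[C@H](CO)NC(=O)OC(C)(C)C
F4 | step 9 | (2S)-2-amino-1-hydroxynon-8-en-3-one hydrochloride | C=CCCCCC(=O)[C@H](CO)N.Cl
F5 | step 9 | N-[(2S)-1-hydroxy-3-oxonon-8-en-2-yl]acetamide | C=CCCCCC(=O)[C@H](CO)NC(C)=O
F6 | step 9 | N-[(2S)-13-(3,4-dimethyl-5-propylfuran-2-yl)-1-hydroxy-3-oxotridec-8-en-2-yl]acetamide (E/Z mixture) | CCCc1oc(CCCCC=CCCCCC(=O)[C@H](CO)NC(C)=O)c(C)c1C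
F7 | step 7 | tert-butyl (4S)-4-[methoxy(methyl)carbamoyl]-2,2-dimethyl-1,3-oxazolidine-3-carboxylate | CON(C)C(=O)[C@@H]1COC(C)(C)N1C(=O)OC(C)(C)C
F8 | step 7 | tert-butyl (4S)-4-(hex-5-enoyl)-2,2-dimethyl-1,3-oxazolidine-3-carboxylate | C=CCCCC(=O)[C@@H]1COC(C)(C)N1C(=O)OC(C)(C)C
F9 | step 4 | 5-chloropentylmagnesium bromide | ClCCCCC[Mg]Br
F10 | step 4 | (5-chloropentyl)cerium dichloride | ClCCCCC[Ce](Cl)Cl
F11 | step 4 | 2-(5-chloropentyl)-3,4-dimethyl-5-propyl-2,5-dihydrofuran-2-ol | CCCC1OC(O)(CCCCCCl)C(C)=C1C
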